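**Retrosynthetic overview**

- The target is reached by removing two MOM ethers from the protected trans-dihydroflavonol. Its C3 hydroxyl comes from a Rubottom oxidation of the (2S)-flavanone, in which C2 controls C3. C2 comes from an enantioselective copper hydride 1,4-reduction of the flavone.
- The plan rests on C4, the carbonyl carbon of ring C. It lies between aromatic C4a of ring A and the C3–C2 unit that ends at O1, so it is traced back to carbon monoxide. The flavone is cut into a ring A ortho-iodophenol (C4a–I, C8a–OH), CO, and a ring B arylacetylene (C3 and C2), forming C4a–C4, C4–C3 and O1–C2 in one operation.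
- The iodophenol comes from an aromatic Claisen rearrangement of a 1,1-dimethylallyl ether, which puts the prenyl group on C8 while the iodine blocks the other ortho carbon. That ether comes from 5-methoxyresorcinol by iodination between the hydroxyls and mono-MOM protection. The alkyne comes from 4-iodophenol and trimethylsilylacetylene.
- Rings A and B are bought as aromatic starting materials; ring C is the only ring formed, in step 9.

Key step: step 9

Assumption: (S)-DTBM-SEGPHOS is written in step 10 as the ligand antipode that delivers hydride to the C2 face giving the (2S)-flavanone; if the sense of induction is the opposite, the (R)-ligand is used and nothing else changes.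

**Step 1**
Reactants: 1 5-methoxyresorcinol
Product: 2 2-iodo-5-methoxybenzene-1,3-diol
Conditions: I2 (1.0 equiv), NaHCO3, THF/H2O, 0 °C
Reagents that add atoms: iodine, II
Why: Electrophilic aromatic iodination under bicarbonate buffering should take the carbon between the two hydroxyls, as it does for resorcinol and its 5-substituted congeners, and one equivalent of I2 at 0 °C limits polyiodination.

**Step 2**
Reactants: 2 2-iodo-5-methoxybenzene-1,3-diol
Product: 3 2-iodo-5-methoxy-3-(methoxymethoxy)phenol
Conditions: MOMCl (1.0 equiv), i-Pr2NEt, CH2Cl2, 0 °C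
Reagents that add atoms: chloromethyl methyl ether, COCCl
Why: Williamson-type O-alkylation with a limiting amount of MOMCl; the two hydroxyls of 2 are equivalent by symmetry, so the mono-ether is a single constitution, and unreacted 2 and the bis-ether are separable and can be recycled.

**Step 3**
Reactants: 3 2-iodo-5-methoxy-3-(methoxymethoxy)phenol; 4 3-chloro-3-methylbut-1-yne
Product: 5 2-iodo-5-methoxy-1-(methoxymethoxy)-3-[(2-methylbut-3-yn-2-yl)oxy]benzene
Conditions: DBU, CuCl2·2H2O (1 mol%), MeCN, 0 °C
Reagents that add atoms: none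
Why: Copper-catalysed propargylic etherification of a phenol with a tertiary propargylic chloride, which O-alkylates ortho-substituted phenols at 0 °C and leaves the aryl iodide alone.

**Step 4**
Reactants: 5 2-iodo-5-methoxy-1-(methoxymethoxy)-3-[(2-methylbut-3-yn-2-yl)oxy]benzene
Product: 6 2-iodo-5-methoxy-1-(methoxymethoxy)-3-[(2-methylbut-3-en-2-yl)oxy]benzene
Conditions: H2 (1 atm), Pd/CaCO3 poisoned with Pb(OAc)2 (Lindlar catalyst), quinoline, EtOAc, rt
Reagents that add atoms: none
Why: Lindlar semi-hydrogenation of the terminal alkyne to the vinyl group; the lead- and quinoline-poisoned catalyst and stopping after one equivalent of H2 should spare the aryl iodide and the new alkene.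

**Step 5**
Reactants: 6 2-iodo-5-methoxy-1-(methoxymethoxy)-3-[(2-methylbut-3-en-2-yl)oxy]benzene
Product: 8 2-iodo-5-methoxy-3-(methoxymethoxy)-6-(3-methylbut-2-en-1-yl)phenol, via ortho-dienone 7 (not isolated)
Conditions: PhNEt2, 140 °C
Reagents that add atoms: none
Why: Aromatic Claisen rearrangement: the [3,3] shift can end productively only at the free ortho carbon because the other one carries iodine, the allyl inversion turns the 1,1-dimethylallyl ether into a prenyl group, and tautomerisation of dienone 7 gives the phenol, while the amine solvent suppresses acid-catalysed ether cleavage and chroman formation.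

**Step 6**
Reactants: 9 4-iodophenol
Product: 10 1-iodo-4-(methoxymethoxy)benzene
Conditions: MOMCl, i-Pr2NEt, CH2Cl2, 0 °C to rt
Reagents that add atoms: chloromethyl methyl ether, COCCl
Why: Williamson-type MOM protection of an unhindered phenol.

**Step 7**
Reactants: 10 1-iodo-4-(methoxymethoxy)benzene; 11 ethynyltrimethylsilane
Product: 12 {[4-(methoxymethoxy)phenyl]ethynyl}trimethylsilane
Conditions: PdCl2(PPh3)2 (2 mol%), CuI (4 mol%), Et3N, THF, rt
Reagents that add atoms: none
Why: Sonogashira coupling of an aryl iodide with a terminal alkyne, which runs at room temperature and tolerates the MOM ether.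

**Step 8**
Reactants: 12 {[4-(methoxymethoxy)phenyl]ethynyl}trimethylsilane
Product: 13 1-ethynyl-4-(methoxymethoxy)benzene
Conditions: K2CO3 (cat.), MeOH, rt
Reagents that add atoms: none
Why: Base-catalysed methanolysis of the alkynyl C–Si bond (protodesilylation), to which the MOM ether is inert.

**Step 9**
Reactants: 8 2-iodo-5-methoxy-3-(methoxymethoxy)-6-(3-methylbut-2-en-1-yl)phenol; 13 1-ethynyl-4-(methoxymethoxy)benzene; 14 carbon monoxide
Product: 17 7-methoxy-5-(methoxymethoxy)-2-[4-(methoxymethoxy)phenyl]-8-(3-methylbut-2-en-1-yl)-4H-chromen-4-one, via ynone 15 (not isolated), via enaminone 16 (not isolated)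
Conditions: 14 (1 atm, balloon), PdCl2(PPh3)2 (5 mol%), dppp (5 mol%), thiourea (5 mol%), Et2NH, 40 °C
Reagents that add atoms: none
Why: Zerovalent palladium, formed in the flask from the divalent precatalyst PdCl2(PPh3)2, inserts into the C–I bond of 8, CO insertion gives the aroylpalladium iodide, and amine-assisted transfer of the acetylide of 13 followed by reductive elimination forms C4a–C4 and C4–C3 and gives ynone 15. Et2NH then adds to 15 in conjugate fashion to give enaminone 16, and the neighbouring phenol replaces the amine at C2 by addition–elimination, which forms O1–C2. The closest known reaction type is the palladium-catalysed carbonylative Sonogashira coupling–cyclisation of 2-iodophenols with terminal arylacetylenes to flavones. Ring C closes in the 6-endo mode (6-endo-trig on the enaminone, formally 6-endo-dig on the ynone), and no stereocentre is formed. The step needs six- over five-membered closure and carbonylative over direct coupling: the first is secured by passing through the enaminone, whose amine-bearing carbon is the only electrophilic site offered to the phenol, the second by the electron-rich aryl–palladium bond, which takes up CO quickly, and by the absence of copper. The position of the iodide fixes the ring A substitution pattern, and the prenyl alkene and both MOM ethers should be untouched.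

**Step 10**
Reactants: 17 7-methoxy-5-(methoxymethoxy)-2-[4-(methoxymethoxy)phenyl]-8-(3-methylbut-2-en-1-yl)-4H-chromen-4-one
Product: 19 (2S)-7-methoxy-5-(methoxymethoxy)-2-[4-(methoxymethoxy)phenyl]-8-(3-methylbut-2-en-1-yl)chroman-4-one, via silyl enol ether 18 (not isolated)
Conditions: Cu(OAc)2 (5 mol%), (S)-DTBM-SEGPHOS (5.5 mol%), (EtO)2MeSiH, toluene, 0 °C to rt; then 1 M aq HCl, THF, 0 °C (brief)
Reagents that add atoms: none
Why: Enantioselective copper hydride conjugate reduction (asymmetric 1,4-hydrosilylation) of the chromone-type vinylogous ester: the bisphosphine-ligated copper hydride delivers hydride to C2 from the face chosen by the chiral ligand, which sets C2 as S, and the product stays masked as silyl enol ether 18 until work-up so that the C4 carbonyl is not reduced further, while the isolated prenyl alkene and the MOM ethers do not react.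

**Step 11**
Reactants: 19 (2S)-7-methoxy-5-(methoxymethoxy)-2-[4-(methoxymethoxy)phenyl]-8-(3-methylbut-2-en-1-yl)chroman-4-one
Product: 20 (2S)-7-methoxy-5-(methoxymethoxy)-2-[4-(methoxymethoxy)phenyl]-8-(3-methylbut-2-en-1-yl)-4-(trimethylsilyloxy)-2H-chromene
Conditions: TMSOTf, Et3N, CH2Cl2, −78 to 0 °C; non-aqueous work-up, used crude
Reagents that add atoms: trimethylsilyl trifluoromethanesulfonate, C[Si](C)(C)OS(=O)(=O)C(F)(F)F
Why: Soft enolisation of the ketone with a silyl triflate and a tertiary amine gives the only possible enol silane (C3=C4) without a free enolate, so C2 cannot be lost by ring opening to a chalcone, and the excess amine protects the MOM ethers from the silyl triflate.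

**Step 12**
Reactants: 20 (2S)-7-methoxy-5-(methoxymethoxy)-2-[4-(methoxymethoxy)phenyl]-8-(3-methylbut-2-en-1-yl)-4-(trimethylsilyloxy)-2H-chromene
Product: 22 (2R,3R)-3-hydroxy-7-methoxy-5-(methoxymethoxy)-2-[4-(methoxymethoxy)phenyl]-8-(3-methylbut-2-en-1-yl)chroman-4-one, via silyloxy epoxide 21 (not isolated)
Conditions: DMDO (1.05 equiv), acetone/CH2Cl2, −78 °C; then citric acid, MeOH, 0 °C
Reagents that add atoms: dimethyldioxirane, CC1(C)OO1
Why: Rubottom oxidation: DMDO should epoxidise the electron-rich enol silane much faster than the trisubstituted prenyl alkene at −78 °C and from the face opposite the C2 aryl group, so that methanolysis of silyloxy epoxide 21 gives the 3-hydroxy ketone with the 2,3-trans relationship, which sets C3 as R under control of C2.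

**Step 13**
Reactants: 22 (2R,3R)-3-hydroxy-7-methoxy-5-(methoxymethoxy)-2-[4-(methoxymethoxy)phenyl]-8-(3-methylbut-2-en-1-yl)chroman-4-one
Product: 23 (2R,3R)-3,5-dihydroxy-2-(4-hydroxyphenyl)-7-methoxy-8-(3-methylbut-2-en-1-yl)chroman-4-one
Conditions: HCl (1.25 M in MeOH), 40 °C
Reagents that add atoms: none
Why: Acid-catalysed transacetalisation removes both MOM ethers as dimethoxymethane; the prenyl group has no free ortho hydroxyl to cyclise onto (its neighbours are the C7 methyl ether and O1), and the mild, base-free conditions should leave the trans stereocentres at C2 and C3 unchanged.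

**Compound list**

1 | 5-methoxyresorcinol | COc1cc(O)cc(O)c1 | starting material
2 | 2-iodo-5-methoxybenzene-1,3-diol | COc1cc(O)c(I)c(O)c1 | intermediate
3 | 2-iodo-5-methoxy-3-(methoxymethoxy)phenol | COCOc1cc(OC)cc(O)c1I | intermediate
4 | 3-chloro-3-methylbut-1-yne | CC(C)(Cl)C#C | starting material
5 | 2-iodo-5-methoxy-1-(methoxymethoxy)-3-[(2-methylbut-3-yn-2-yl)oxy]benzene | COCOc1cc(OC)cc(OC(C)(C)C#C)c1I | intermediate
6 | 2-iodo-5-methoxy-1-(methoxymethoxy)-3-[(2-methylbut-3-en-2-yl)oxy]benzene | COCOc1cc(OC)cc(OC(C)(C)C=C)c1I | intermediate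
7 | ortho-dienone, not isolated: 2-iodo-5-methoxy-3-(methoxymethoxy)-6-(3-methylbut-2-en-1-yl)cyclohexa-2,4-dien-1-one (racemic at C6) | COC1=CC(OCOC)=C(I)C(=O)C1CC=C(C)C | intermediate
8 | 2-iodo-5-methoxy-3-(methoxymethoxy)-6-(3-methylbut-2-en-1-yl)phenol | COc1cc(OCOC)c(I)c(O)c1CC=C(C)C | intermediate
9 | 4-iodophenol | Oc1ccc(I)cc1 | starting material
10 | 1-iodo-4-(methoxymethoxy)benzene | COCOc1ccc(I)cc1 | intermediate
11 | ethynyltrimethylsilane (trimethylsilylacetylene) | C#C[Si](C)(C)C | starting material
12 | {[4-(methoxymethoxy)phenyl]ethynyl}trimethylsilane | COCOc1ccc(C#C[Si](C)(C)C)cc1 | intermediate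
13 | 1-ethynyl-4-(methoxymethoxy)benzene | C#Cc1ccc(OCOC)cc1 | intermediate
14 | carbon monoxide | [C-]#[O+] | starting material
15 | ynone, not isolated: 1-[2-hydroxy-4-methoxy-6-(methoxymethoxy)-3-(3-methylbut-2-en-1-yl)phenyl]-3-[4-(methoxymethoxy)phenyl]prop-2-yn-1-one | COc1cc(OCOC)c(C(=O)C#Cc2ccc(OCOC)cc2)c(O)c1CC=C(C)C | intermediate
16 | enaminone, not isolated: 3-(diethylamino)-1-[2-hydroxy-4-methoxy-6-(methoxymethoxy)-3-(3-methylbut-2-en-1-yl)phenyl]-3-[4-(methoxymethoxy)phenyl]prop-2-en-1-one (alkene geometry not fixed) | COc1cc(OCOC)c(C(=O)C=C(N(CC)CC)c2ccc(OCOC)cc2)c(O)c1CC=C(C)C | intermediate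
17 | 7-methoxy-5-(methoxymethoxy)-2-[4-(methoxymethoxy)phenyl]-8-(3-methylbut-2-en-1-yl)-4H-chromen-4-one (7-methoxy-5,4'-bis(methoxymethoxy)-8-prenylflavone) | COc1cc(OCOC)c2c(c1CC=C(C)C)oc(-c1ccc(OCOC)cc1)cc2=O | intermediate
18 | silyl enol ether, not isolated: (2S)-4-{[diethoxy(methyl)silyl]oxy}-7-methoxy-5-(methoxymethoxy)-2-[4-(methoxymethoxy)phenyl]-8-(3-methylbut-2-en-1-yl)-2H-chromene | COc1cc(OCOC)c2c(c1CC=C(C)C)O[C@H](c1ccc(OCOC)cc1)C=C2O[Si](C)(OCC)OCC | intermediate
19 | (2S)-7-methoxy-5-(methoxymethoxy)-2-[4-(methoxymethoxy)phenyl]-8-(3-methylbut-2-en-1-yl)chroman-4-one | COc1cc(OCOC)c2c(c1CC=C(C)C)O[C@H](c1ccc(OCOC)cc1)CC2=O | intermediate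
20 | (2S)-7-methoxy-5-(methoxymethoxy)-2-[4-(methoxymethoxy)phenyl]-8-(3-methylbut-2-en-1-yl)-4-(trimethylsilyloxy)-2H-chromene | COc1cc(OCOC)c2c(c1CC=C(C)C)O[C@H](c1ccc(OCOC)cc1)C=C2O[Si](C)(C)C | intermediate
21 | silyloxy epoxide, not isolated: 3,4-epoxide of 20, epoxide oxygen on the face opposite the C2 aryl group, C4 carrying the trimethylsilyloxy group | COc1cc(OCOC)c2c(c1CC=C(C)C)O[C@H](c1ccc(OCOC)cc1)[C@H]3O[C@]32O[Si](C)(C)C | intermediate
22 | (2R,3R)-3-hydroxy-7-methoxy-5-(methoxymethoxy)-2-[4-(methoxymethoxy)phenyl]-8-(3-methylbut-2-en-1-yl)chroman-4-one (2,3-trans) | COc1cc(OCOC)c2c(c1CC=C(C)C)O[C@H](c1ccc(OCOC)cc1)[C@@H](O)C2=O | intermediate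
23 | (2R,3R)-3,5-dihydroxy-2-(4-hydroxyphenyl)-7-methoxy-8-(3-methylbut-2-en-1-yl)chroman-4-one (2,3-trans) | COc1cc(O)c2c(c1CC=C(C)C)O[C@H](c1ccc(O)cc1)[C@@H](O)C2=O | target

**Step count**

Total: 13 steps. Longest linear sequence: 10 steps (steps 1–5 and 9–13); steps 6–8 form the ring B branch.

**Steps most likely to fail**

Step 9. Oxidative addition into the di-ortho-substituted, electron-rich C–I bond may be slow, the aroylpalladium species may be intercepted by Et2NH to give an amide, or coupling may proceed without CO uptake. The fallback brings C4 in as an aldehyde carbon instead of CO and sets out from 8 and 13. Compound 13 is lithiated (n-BuLi, THF, −78 °C) and formylated with DMF to give 3-[4-(methoxymethoxy)phenyl]prop-2-ynal F1. Compound 8 is converted with t-BuLi (3 equiv, THF, −78 °C) into the lithium 2-lithiophenoxide by deprotonation and iodine–lithium exchange and added to F1. This gives the racemic propargylic alcohol 2-{1-hydroxy-3-[4-(methoxymethoxy)phenyl]prop-2-yn-1-yl}-5-methoxy-3-(methoxymethoxy)-6-(3-methylbut-2-en-1-yl)phenol F2. MnO2 (CH2Cl2, rt) oxidises F2 to ynone 15, which is then isolated, and Et2NH in EtOH closes ring C through 16. The fallback comes back to the route at 17.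

Step 10. The electron-rich, peri-substituted vinylogous ester may convert slowly, the C4 carbonyl may be over-reduced, or the facial discrimination at C2 may be insufficient. The fallback sets out from 17 and replaces asymmetric catalysis by resolution. Non-selective 1,4-reduction with LiBH(s-Bu)3 (THF, −78 °C) gives racemic 7-methoxy-5-(methoxymethoxy)-2-[4-(methoxymethoxy)phenyl]-8-(3-methylbut-2-en-1-yl)chroman-4-one F3. Kinetic resolution by asymmetric transfer hydrogenation follows (RuCl(p-cymene)[(R,R)-TsDPEN] or its enantiomer, HCO2H/Et3N, rt), with the catalyst antipode chosen so that the (2R)-ketone is reduced faster. This converts the unwanted enantiomer into (2R,4R)-7-methoxy-5-(methoxymethoxy)-2-[4-(methoxymethoxy)phenyl]-8-(3-methylbut-2-en-1-yl)chroman-4-ol F4 (2,4-cis), which is separated by chromatography. The unreacted (2S)-ketone is recovered, and the fallback comes back to the route at 19.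

Step 12. The prenyl alkene may be epoxidised in competition, the enol silane may hydrolyse before it is oxidised, or the oxidant may approach syn to the aryl group and give the cis isomer. The fallback sets out from 19 and uses an enolate and an aprotic oxygen-transfer reagent instead of an enol silane and a dioxirane. The potassium enolate is generated with KN(SiMe3)2 (THF, −78 °C, short enolate lifetime to avoid ring opening) and hydroxylated with 2-(phenylsulfonyl)-3-phenyloxaziridine. This oxidant does not epoxidise isolated alkenes at that temperature and should again approach anti to the C2 aryl group. The 3-hydroxy ketone is obtained directly, without 20 and 21, and the fallback comes back to the route at 22.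

**Further compounds**

F1 | step 9 | 3-[4-(methoxymethoxy)phenyl]prop-2-ynal | O=CC#Cc1ccc(OCOC)cc1
F2 | step 9 | racemic 2-{1-hydroxy-3-[4-(methoxymethoxy)phenyl]prop-2-yn-1-yl}-5-methoxy-3-(methoxymethoxy)-6-(3-methylbut-2-en-1-yl)phenol | COc1cc(OCOC)c(C(O)C#Cc2ccc(OCOC)cc2)c(O)c1CC=C(C)C
F3 | step 10 | racemic 7-methoxy-5-(methoxymethoxy)-2-[4-(methoxymethoxy)phenyl]-8-(3-methylbut-2-en-1-yl)chroman-4-one | COc1cc(OCOC)c2c(c1CC=C(C)C)OC(c1ccc(OCOC)cc1)CC2=O
F4 | step 10 | (2R,4R)-7-methoxy-5-(methoxymethoxy)-2-[4-(methoxymethoxy)phenyl]-8-(3-methylbut-2-en-1-yl)chroman-4-ol (2,4-cis) | COc1cc(OCOC)c2c(c1CC=C(C)C)O[C@@H](c1ccc(OCOC)cc1)C[C@H]2O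
F0 | step 12 | none | none
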